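**Retrosynthetic overview**

1. The triene is made last: Stille union at C15–C16 of the core 2-iodo-1-alkene 28 with the (1E,3Z)-dienylstannane 36, which comes from propargyl alcohol, homoprenyl bromide and (E)-1,2-bis(tributylstannyl)ethene.
2. 28 comes from tricyclic ketone 10: enol triflate B-alkyl Suzuki coupling and hydroboration move the carbonyl from C6 to C7 and install the C6 hydroxypropyl chain; isopropenyl addition and Babler–Dauben transposition then give the (2Z)-enal.
3. Key disconnection: C11–C26 together with O–C10, by intramolecular nitrile oxide cycloaddition of the monocyclic nitro enone 8. The isoxazoline is a temporary ring, opened at N–O and reduced at C26.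
4. Enabling feature: the ring B carbinol carbon C26 and the tertiary oxygen on C10 are 1,3-related through the spiro atom C11 and cis on ring A. The array O–C26–C11–C10(CH3)–O is therefore the retron of a 2-isoxazoline fused to ring B at C11–C26 and to ring A at C10–C11.
5. Ring order: ring A is bought (cyclohexane-1,3-dione); ring B and the isoxazoline form in the key step; the isoxazoline is then opened. One catalytic stereocentre (C14) relays to C11 and C10 (key step), C26 (directed reduction) and C6 (hydroboration).

Key step: step 5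

Remark (locants): biogenetic numbering is used throughout. C1 is the aldehyde carbon and C2 its alpha-carbon; C3–C5 are the hydroxypropyl chain (C3 carries OH). C6–C11 are ring A (cyclohexane): C6 bears the chain, C7 the alkylidene, C10 is the tertiary carbinol, C11 the spiro atom. C12–C14 and C26 are ring B (cyclopentane): C26 is the carbinol carbon, C14 bears the side chain. C15(=C27H2)–C16=C17–C18=C19 is the triene and C28 is the CH2OAc carbon.

Remark (assumption): compounds 1, 12, 30 and 35 are taken as commercial. The (S)-configured prolinol silyl ether is assumed to show its usual facial sense with enal 1.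

**Route**

Step 1
Reactants: 1 (E)-4,4-dimethoxybut-2-enal; 2 nitromethane
Product: 3 (R)-4,4-dimethoxy-3-(nitromethyl)butanal
Conditions: (S)-2-[diphenyl(trimethylsilyloxy)methyl]pyrrolidine (10 mol %), PhCO2H (20 mol %), MeOH, rt
Reagents that add atoms: none
Why: Iminium-catalysed asymmetric Michael addition of nitromethane to an enal, in which the (E)-iminium ion should be attacked at the future C14 on the face not covered by the CPh2(OSiMe3) group (the sense that gives the S adduct from cinnamaldehyde; the descriptor is R here because CH(OMe)2 outranks CH2NO2).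

Step 2
Reactants: 3 (R)-4,4-dimethoxy-3-(nitromethyl)butanal; 4 cyclohexane-1,3-dione
Product: 6 2-[(3R)-4,4-dimethoxy-3-(nitromethyl)butyl]cyclohexane-1,3-dione, via alkylidene dione 5 (not isolated)
Conditions: L-proline (20 mol %), diethyl 2,6-dimethyl-1,4-dihydropyridine-3,5-dicarboxylate (Hantzsch ester), CH2Cl2, rt
Reagents that add atoms: none
Why: Amine-catalysed Knoevenagel condensation followed by conjugate transfer hydrogenation from the Hantzsch ester (three-component reductive alkylation of a 1,3-dione) forms the C11–C12 bond without touching C14, which is not alpha to any carbonyl group.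

Step 3
Reactants: 6 2-[(3R)-4,4-dimethoxy-3-(nitromethyl)butyl]cyclohexane-1,3-dione
Product: 7 2-[(3R)-4,4-dimethoxy-3-(nitromethyl)butyl]-3-oxocyclohex-1-en-1-yl trifluoromethanesulfonate
Conditions: Tf2O, Et3N, CH2Cl2, −78 °C
Reagents that add atoms: trifluoromethanesulfonic anhydride O=S(=O)(OS(=O)(=O)C(F)(F)F)C(F)(F)F
Why: O-Sulfonylation of the vinylogous acid (enol triflate formation) at low temperature, where the far more acidic dione is the only site deprotonated by Et3N, so the nitroalkane stays intact.

Step 4
Reactants: 7 2-[(3R)-4,4-dimethoxy-3-(nitromethyl)butyl]-3-oxocyclohex-1-en-1-yl trifluoromethanesulfonate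
Product: 8 2-[(3R)-4,4-dimethoxy-3-(nitromethyl)butyl]-3-methylcyclohex-2-en-1-one (nitro enone)
Conditions: SnMe4, Pd(PPh3)4 (5 mol %), LiCl, THF, 65 °C
Reagents that add atoms: tetramethylstannane C[Sn](C)(C)C
Why: Stille cross-coupling of the vinylogous acyl triflate installs the C10 methyl group under neutral conditions, which avoids nitronate formation and its conjugate addition to the enone.

Step 5
Reactants: 8 2-[(3R)-4,4-dimethoxy-3-(nitromethyl)butyl]-3-methylcyclohex-2-en-1-one
Product: 10 tricyclic isoxazoline ketone (C6 ketone; 2-isoxazoline C26=N–O–C10 fused to ring B at C11–C26 and to ring A at C10–C11; C14–CH(OMe)2 cis to C6), via nitrile oxide 9 (not isolated)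
Conditions: PhNCO (slow addition), Et3N (cat.), toluene (0.01 M), rt → 60 °C
Reagents that add atoms: none
Why: Phenyl isocyanate and Et3N dehydrate the primary nitro group of 8 to nitrile oxide 9, which adds as a 1,3-dipole across the tetrasubstituted C10=C11 enone bond in a concerted, suprafacial [3+2] event; the closest known reaction type is the intramolecular nitrile oxide–olefin cycloaddition of ω-nitroalkenes to cyclopentane-fused 2-isoxazolines, enone dipolarophiles included. Ring B closes by C26–C11 bond formation in the exo (fused) mode set by the three-carbon tether C12–C13–C14, and the temporary isoxazoline closes by O–C10 bond formation in the same event. The regiochemistry needed (carbon to C11, oxygen to C10) is secured twice: the tether can reach only C11 without building a bridged ring, and the enone polarisation places the dipole oxygen on the beta-carbon C10. Because the addition is suprafacial, the quaternary spiro carbon C11 and the tertiary C10–O centre are created together, with C26 and the C10 oxygen cis on ring A as in the target. The face of the enone is chosen by the C14 stereocentre: in the forming five-membered ring its CH(OMe)2 group should lie beside the flat C6 carbonyl and not over the C10 methyl group, which gives the C14/C11 relation of the target. The step also needs cyclisation to outrun dimerisation of the dipole, which high dilution and slow generation of 9 secure.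

Step 6
Reactants: 10 tricyclic isoxazoline ketone
Product: 11 C6 enol triflate of 10 (C6=C7)
Conditions: KN(SiMe3)2, PhNTf2, THF, −78 °C
Reagents that add atoms: N-phenylbis(trifluoromethanesulfonimide) O=S(=O)(N(c1ccccc1)S(=O)(=O)C(F)(F)F)C(F)(F)F
Why: Kinetic enolate formation and O-triflation, in which only C7 can be deprotonated because C11 is quaternary, so a single enol triflate can form.

Step 7
Reactants: 11 C6 enol triflate; 12 allyl tert-butyldimethylsilyl ether
Product: 14 C6-[3-(tert-butyldimethylsilyloxy)propyl] cyclohexene isoxazoline (C6=C7), via B-alkyl-9-BBN 13 (not isolated)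
Conditions: 12, 9-BBN, THF, rt; then 11, PdCl2(dppf) (5 mol %), AsPh3, Cs2CO3, DMF/H2O, rt
Reagents that add atoms: none
Why: Anti-Markovnikov hydroboration of 12 with 9-BBN and B-alkyl Suzuki–Miyaura coupling of borane 13 with the hindered enol triflate, a reliable way to attach a primary sp3 carbon next to a quaternary centre.

Step 8
Reactants: 14 C6-[3-(tert-butyldimethylsilyloxy)propyl] cyclohexene isoxazoline
Product: 16 beta-hydroxy ketone (C26 ketone, C10 tertiary alcohol, C6=C7), via hydroxy imine 15 (not isolated)
Conditions: H2 (1 atm), Raney nickel (Ni), B(OH)3, MeOH/H2O 5:1, rt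
Reagents that add atoms: water O
Why: Hydrogenolysis of the isoxazoline N–O bond over Raney nickel with boric acid, which hydrolyses imine 15 at once and so unmasks the aldol without retro-aldol cleavage or epimerisation at C14, while the hindered trisubstituted alkene should survive.

Step 9
Reactants: 16 beta-hydroxy ketone
Product: 17 anti-1,3-diol (C26–OH cis to C6 and to the C14 substituent, trans to C10 on ring B; C26 and C10–OH cis on ring A)
Conditions: Me4NBH(OAc)3, MeCN/AcOH, −20 °C
Reagents that add atoms: none
Why: Evans–Saksena reduction, in which the C10 hydroxyl exchanges onto boron and delivers hydride intramolecularly to the face of the C26 carbonyl syn to C10 (also the face anti to the C14 substituent), setting C26 as the anti-1,3-diol.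

Step 10
Reactants: 17 anti-1,3-diol
Product: 18 di-tert-butylsilylene acetal of 17 (Si bridges O–C26 and O–C10)
Conditions: tBu2Si(OTf)2, 2,6-lutidine, CH2Cl2, 0 °C
Reagents that add atoms: di-tert-butylsilyl bis(trifluoromethanesulfonate) CC(C)(C)[Si](OS(=O)(=O)C(F)(F)F)(OS(=O)(=O)C(F)(F)F)C(C)(C)C
Why: Cyclic silylene formation with the bis(triflate) protects the secondary and the tertiary hydroxyl in one operation and places a bulky ring over the oxygenated face of ring A.

Step 11
Reactants: 18 silylene-protected alkene
Product: 20 C7 alcohol (C6–H and C7–OH on the face opposite the silylene; C6 chain cis to C26), via alkylborane 19 (not isolated)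
Conditions: BH3·THF, THF, 0 °C → rt; then NaOH, H2O2, 0 °C
Reagents that add atoms: hydrogen peroxide OO
Why: Hydroboration–oxidation, in which BH3 should add syn from the face opposite the silylene ring, hydrogen to C6 and boron to the less substituted C7, so that the C6 chain ends cis to C26 as in the target, and the C–B bond is oxidised with retention.

Step 12
Reactants: 20 C7 alcohol
Product: 21 C15 aldehyde
Conditions: PPTS, acetone/H2O, 45 °C
Reagents that add atoms: water O
Why: Mild acid-catalysed hydrolysis of the dimethyl acetal that the silyl ether and the silylene should tolerate, with no new stereocentre and only brief exposure of C14 as an alpha-branched aldehyde.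

Step 13
Reactants: 21 C15 aldehyde
Product: 22 terminal alkyne (C15≡C27)
Conditions: dimethyl (1-diazo-2-oxopropyl)phosphonate, K2CO3, MeOH, 0 °C → rt
Reagents that add atoms: dimethyl (1-diazo-2-oxopropyl)phosphonate COP(=O)(OC)C(=[N+]=[N-])C(C)=O
Why: Seyferth–Gilbert homologation in its Ohira–Bestmann form converts the aldehyde into the terminal alkyne under weakly basic conditions that alpha-branched, beta-silyloxy aldehydes normally survive without epimerisation.

Step 14
Reactants: 22 terminal alkyne
Product: 24 2-iodo-1-alkene (C15(I)=C27H2) with free C7 alcohol, via alkenylalane 23 (not isolated)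
Conditions: Ni(dppp)Cl2 (3 mol %), iBu2AlH, THF, 0 °C → rt; then I2, THF, −78 → 0 °C
Reagents that add atoms: iodine II
Why: Nickel-catalysed alpha-selective hydroalumination of the terminal alkyne places aluminium on the internal carbon C15, and iodinolysis of the C–Al bond with retention gives the 2-iodo-1-alkene at a stage where no carbonyl group is present.

Step 15
Reactants: 24 2-iodo-1-alkene alcohol
Product: 25 C7 ketone
Conditions: Dess–Martin periodinane, NaHCO3, CH2Cl2, rt
Reagents that add atoms: none
Why: Dess–Martin oxidation of the secondary C7 alcohol under buffered, non-enolising conditions, so that the adjacent C6 stereocentre is not epimerised.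

Step 16
Reactants: 25 C7 ketone
Product: 26 C7 tertiary allylic alcohol bearing an isopropenyl group (C7 epimers)
Conditions: CH2=C(CH3)MgBr, CeCl3, THF, −78 °C
Reagents that add atoms: isopropenylmagnesium bromide CC(=C)[Mg]Br
Why: 1,2-Addition of the weakly basic organocerium reagent to the hindered, enolisable ketone, in which the new C7 carbinol centre is formed as a mixture that is destroyed in the next step.

Step 17
Reactants: 26 C7 tertiary allylic alcohol
Product: 27 silyl-protected (2Z)-enal
Conditions: pyridinium chlorochromate (C5H5NH)[CrO3Cl], NaOAc, 4 Å MS, CH2Cl2, rt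
Reagents that add atoms: pyridinium chlorochromate [O-][Cr](=O)(=O)Cl.c1cc[nH+]cc1
Why: Babler–Dauben oxidative transposition, in which the chromate ester of the tertiary allylic alcohol undergoes a [3,3]-shift and the primary chromate is oxidised to the enal; the 2Z geometry is expected because in the reacting rotamer the small =CH2 terminus (the future C1), not the methyl group, lies beside the more substituted C6, and a minor 2E isomer can be separated.

Step 18
Reactants: 27 silyl-protected (2Z)-enal
Product: 28 core vinyl iodide triol (C3–OH, C10–OH, C26–OH free; enal; C15 iodide)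
Conditions: HF·pyridine, pyridine, THF, 0 °C → rt
Reagents that add atoms: none
Why: Fluoride-mediated desilylation removes the primary silyl ether and the silylene together without touching the enal, the vinyl iodide or the tertiary alcohol.

Step 19
Reactants: 29 prop-2-yn-1-ol; 30 5-bromo-2-methylpent-2-ene
Product: 33 (Z)-3-iodo-2-(4-methylpent-3-en-1-yl)prop-2-en-1-ol, via homoprenyl Grignard reagent 31 (not isolated), via alkenylmagnesium alkoxide 32 (not isolated)
Conditions: 30, Mg, THF; then 29, CuI (10 mol %), Et2O, −10 °C → rt; then I2, THF, −20 °C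
Reagents that add atoms: iodine II
Why: Copper-catalysed anti-carbomagnesiation of the magnesium alkoxide of propargyl alcohol (carbon group to C19, magnesium to C18 in a five-membered chelate) and iodinolysis with retention fix the C18=C19 geometry with iodine cis to CH2OH.

Step 20
Reactants: 33 (Z)-3-iodo-2-(4-methylpent-3-en-1-yl)prop-2-en-1-ol
Product: 34 (Z)-3-iodo-2-(4-methylpent-3-en-1-yl)prop-2-en-1-yl acetate
Conditions: Ac2O, pyridine, DMAP (cat.), CH2Cl2, 0 °C
Reagents that add atoms: acetic anhydride CC(=O)OC(C)=O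
Why: Standard acylation of the primary allylic alcohol under nucleophilic catalysis places the only acetate of the target before any other free hydroxyl is present.

Step 21
Reactants: 34 (Z)-3-iodo-2-(4-methylpent-3-en-1-yl)prop-2-en-1-yl acetate; 35 (E)-1,2-bis(tributylstannyl)ethene
Product: 36 (2Z,4E)-2-(4-methylpent-3-en-1-yl)-5-(tributylstannyl)penta-2,4-dien-1-yl acetate (dienylstannane)
Conditions: PdCl2(MeCN)2 (5 mol %), 35 in excess, DMF, rt
Reagents that add atoms: none
Why: Stille coupling with retention at both alkenes, in which an excess of the distannane limits the reaction to mono-coupling and delivers the (1E,3Z)-dienylstannane.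

Step 22
Reactants: 28 core vinyl iodide triol; 36 dienylstannane
Product: 37 CNP0205332.1 (target)
Conditions: Pd2(dba)3 (5 mol %), AsPh3, CuI, DMF, rt, dark
Reagents that add atoms: none
Why: Stille coupling of the 2-iodo-1-alkene with the dienylstannane at room temperature forms the C15–C16 bond with retention of all alkene geometries and tolerates the free hydroxyls, the enal and the allylic acetate, so the sensitive triene appears only in the last step.

**Compound list**

1 | (E)-4,4-dimethoxybut-2-enal | COC(OC)/C=C/C=O | starting material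
2 | nitromethane | C[N+](=O)[O-] | starting material
3 | (R)-4,4-dimethoxy-3-(nitromethyl)butanal | COC(OC)[C@@H](C[N+](=O)[O-])CC=O | intermediate
4 | cyclohexane-1,3-dione | O=C1CCCC(=O)C1 | starting material
5 | 2-[(3R)-4,4-dimethoxy-3-(nitromethyl)butylidene]cyclohexane-1,3-dione (not isolated) | COC(OC)[C@@H](C[N+](=O)[O-])CC=C1C(=O)CCCC1=O | intermediate
6 | 2-[(3R)-4,4-dimethoxy-3-(nitromethyl)butyl]cyclohexane-1,3-dione | COC(OC)[C@@H](C[N+](=O)[O-])CCC1C(=O)CCCC1=O | intermediate
7 | 2-[(3R)-4,4-dimethoxy-3-(nitromethyl)butyl]-3-oxocyclohex-1-en-1-yl trifluoromethanesulfonate | COC(OC)[C@@H](C[N+](=O)[O-])CCC1=C(OS(=O)(=O)C(F)(F)F)CCCC1=O | intermediate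
8 | 2-[(3R)-4,4-dimethoxy-3-(nitromethyl)butyl]-3-methylcyclohex-2-en-1-one | COC(OC)[C@@H](C[N+](=O)[O-])CCC1=C(C)CCCC1=O | intermediate
9 | nitrile oxide of 8 (CH2NO2 replaced by C≡N+–O−; not isolated) | COC(OC)[C@@H](C#[N+][O-])CCC1=C(C)CCCC1=O | intermediate
10 | tricyclic isoxazoline ketone (C6 ketone; isoxazoline C26=N–O–C10; C10 S, C11 S, C14 R; CH(OMe)2 cis to C6) | COC(OC)[C@@H]1CC[C@@]23C(=O)CCC[C@]2(C)ON=C13 | intermediate
11 | C6 enol triflate of 10 (C6=C7) | COC(OC)[C@@H]1CC[C@@]23C(OS(=O)(=O)C(F)(F)F)=CCC[C@]2(C)ON=C13 | intermediate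
12 | allyl tert-butyldimethylsilyl ether | C=CCO[Si](C)(C)C(C)(C)C | starting material
13 | 9-[3-(tert-butyldimethylsilyloxy)propyl]-9-borabicyclo[3.3.1]nonane (not isolated) | CC(C)(C)[Si](C)(C)OCCCB1C2CCCC1CCC2 | intermediate
14 | C6-[3-(tert-butyldimethylsilyloxy)propyl] cyclohexene isoxazoline (C6=C7) | COC(OC)[C@@H]1CC[C@@]23C(CCCO[Si](C)(C)C(C)(C)C)=CCC[C@]2(C)ON=C13 | intermediate
15 | beta-hydroxy imine (C26=NH, C10–OH; not isolated) | COC(OC)[C@@H]1CC[C@]2(C(CCCO[Si](C)(C)C(C)(C)C)=CCC[C@]2(C)O)C1=N | intermediate
16 | beta-hydroxy ketone (C26=O, C10–OH, C6=C7) | COC(OC)[C@@H]1CC[C@]2(C(CCCO[Si](C)(C)C(C)(C)C)=CCC[C@]2(C)O)C1=O | intermediate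
17 | anti-1,3-diol (C26–OH cis to C6 and to the C14 substituent; C26 and C10–OH cis on ring A) | COC(OC)[C@@H]1CC[C@]2(C(CCCO[Si](C)(C)C(C)(C)C)=CCC[C@]2(C)O)[C@@H]1O | intermediate
18 | di-tert-butylsilylene acetal of 17 | COC(OC)[C@@H]1CC[C@]2(C(CCCO[Si](C)(C)C(C)(C)C)=CCC[C@]2(C)O3)[C@@H]1O[Si]3(C(C)(C)C)C(C)(C)C | intermediate
19 | C7 alkylborane, drawn as RBH2 (not isolated) | COC(OC)[C@@H]1CC[C@]2([C@H](CCCO[Si](C)(C)C(C)(C)C)[C@@H](B)CC[C@]2(C)O3)[C@@H]1O[Si]3(C(C)(C)C)C(C)(C)C | intermediate
20 | C7 alcohol (C6 chain cis to C26; C7–OH trans to the chain) | COC(OC)[C@@H]1CC[C@]2([C@H](CCCO[Si](C)(C)C(C)(C)C)[C@@H](O)CC[C@]2(C)O3)[C@@H]1O[Si]3(C(C)(C)C)C(C)(C)C | intermediate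
21 | C15 aldehyde | O=C[C@@H]1CC[C@]2([C@H](CCCO[Si](C)(C)C(C)(C)C)[C@@H](O)CC[C@]2(C)O3)[C@@H]1O[Si]3(C(C)(C)C)C(C)(C)C | intermediate
22 | terminal alkyne (C15≡C27) | C#C[C@@H]1CC[C@]2([C@H](CCCO[Si](C)(C)C(C)(C)C)[C@@H](O)CC[C@]2(C)O3)[C@@H]1O[Si]3(C(C)(C)C)C(C)(C)C | intermediate
23 | alpha-alkenylalane with C7 aluminium alkoxide (not isolated) | C=C([Al](CC(C)C)CC(C)C)[C@@H]1CC[C@]2([C@H](CCCO[Si](C)(C)C(C)(C)C)[C@@H](O[Al](CC(C)C)CC(C)C)CC[C@]2(C)O3)[C@@H]1O[Si]3(C(C)(C)C)C(C)(C)C | intermediate
24 | 2-iodo-1-alkene with C7 alcohol | C=C(I)[C@@H]1CC[C@]2([C@H](CCCO[Si](C)(C)C(C)(C)C)[C@@H](O)CC[C@]2(C)O3)[C@@H]1O[Si]3(C(C)(C)C)C(C)(C)C | intermediate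
25 | C7 ketone | C=C(I)[C@@H]1CC[C@]2([C@H](CCCO[Si](C)(C)C(C)(C)C)C(=O)CC[C@]2(C)O3)[C@@H]1O[Si]3(C(C)(C)C)C(C)(C)C | intermediate
26 | C7 tertiary allylic alcohol with isopropenyl group (C7 epimers) | C=C(I)[C@@H]1CC[C@]2([C@H](CCCO[Si](C)(C)C(C)(C)C)C(O)(C(C)=C)CC[C@]2(C)O3)[C@@H]1O[Si]3(C(C)(C)C)C(C)(C)C | intermediate
27 | silyl-protected (2Z)-enal | C=C(I)[C@@H]1CC[C@]2([C@H](CCCO[Si](C)(C)C(C)(C)C)/C(=C(/C)C=O)CC[C@]2(C)O3)[C@@H]1O[Si]3(C(C)(C)C)C(C)(C)C | intermediate
28 | core vinyl iodide triol (2Z-enal; C15 iodide) | C=C(I)[C@@H]1CC[C@]2([C@H](CCCO)/C(=C(/C)C=O)CC[C@]2(C)O)[C@@H]1O | intermediate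
29 | prop-2-yn-1-ol | C#CCO | starting material
30 | 5-bromo-2-methylpent-2-ene | CC(C)=CCCBr | starting material
31 | (4-methylpent-3-en-1-yl)magnesium bromide (not isolated) | CC(C)=CCC[Mg]Br | intermediate
32 | (Z)-alkenylmagnesium bromide magnesium alkoxide, Mg cis to CH2O (not isolated) | Br[Mg]/C=C(/CCC=C(C)C)CO[Mg]Br | intermediate
33 | (Z)-3-iodo-2-(4-methylpent-3-en-1-yl)prop-2-en-1-ol | I/C=C(/CCC=C(C)C)CO | intermediate
34 | (Z)-3-iodo-2-(4-methylpent-3-en-1-yl)prop-2-en-1-yl acetate | I/C=C(/CCC=C(C)C)COC(C)=O | intermediate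
35 | (E)-1,2-bis(tributylstannyl)ethene | CCCC[Sn](CCCC)(CCCC)/C=C/[Sn](CCCC)(CCCC)CCCC | starting material
36 | (2Z,4E)-2-(4-methylpent-3-en-1-yl)-5-(tributylstannyl)penta-2,4-dien-1-yl acetate | CCCC[Sn](CCCC)(CCCC)/C=C/C=C(/CCC=C(C)C)COC(C)=O | intermediate
37 | CNP0205332.1 (2Z,6R,10S,11S,14S,16E,18Z,26R in biogenetic numbering) | C=C(/C=C/C=C(/CCC=C(C)C)COC(C)=O)[C@@H]1CC[C@]2([C@H](CCCO)/C(=C(/C)C=O)CC[C@]2(C)O)[C@@H]1O | target

**Step count and risks**

Total step count: 22. Longest linear sequence: 19 steps (steps 1–18 and 22).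

Steps most likely to fail:

Step 5. The single C14 stereocentre may discriminate poorly between the two faces of the tetrasubstituted enone, and the hindered dipolarophile may lose to dimerisation of the dipole. The fallback sets out from 8 and comes back at 10; it hands facial control to an allylic stereocentre set by catalysis. Corey–Bakshi–Shibata reduction of 8 ((R)-2-methyl-CBS-oxazaborolidine, BH3·SMe2, THF, −20 °C) should give (1S)-2-[(3R)-4,4-dimethoxy-3-(nitromethyl)butyl]-3-methylcyclohex-2-en-1-ol F1. Silylation (TBSOTf, 2,6-lutidine) gives its tert-butyldimethylsilyl ether F2. PhNCO and Et3N then generate the nitrile oxide F3, which should add anti to the pseudoaxial allylic silyloxy group and give the C6-silyloxy tricyclic isoxazoline F4. Bu4NF gives the C6 alcohol F5, and Dess–Martin oxidation returns ketone 10.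

Step 17. Geometric control may be lost in the [3,3]-transposition or by later isomerisation of the tetrasubstituted enal, which would give a 2Z/2E mixture. The fallback sets out from 25 and comes back at 28; it enforces the geometry with a temporary ring. Selective removal of the primary silyl ether (PPTS, MeOH) gives the C3 alcohol F6. Esterification with 2-(diethoxyphosphoryl)propanoic acid (EDC·HCl, DMAP) gives the phosphonate ester F7. Intramolecular Horner–Wadsworth–Emmons olefination at C7 (LiCl, DBU, MeCN, high dilution) closes the eight-membered lactone F8, whose ring admits only the Z alkene (C1 cis to C6). Reduction with iBu2AlH gives the C1,C3-diol F9, and MnO2 oxidises only the allylic C1 alcohol to the (2Z)-enal F10. HF·pyridine then removes the silylene to give 28.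

Step 11. Borane may be delivered from the wrong face of the C6=C7 alkene, which would place the C6 chain trans to C26.

Further compounds
F1 | step 5 | (1S)-2-[(3R)-4,4-dimethoxy-3-(nitromethyl)butyl]-3-methylcyclohex-2-en-1-ol | COC(OC)[C@@H](C[N+](=O)[O-])CCC1=C(C)CCC[C@@H]1O
F2 | step 5 | tert-butyldimethylsilyl ether of F1 | COC(OC)[C@@H](C[N+](=O)[O-])CCC1=C(C)CCC[C@@H]1O[Si](C)(C)C(C)(C)C
F3 | step 5 | nitrile oxide from F2 | COC(OC)[C@@H](C#[N+][O-])CCC1=C(C)CCC[C@@H]1O[Si](C)(C)C(C)(C)C
F4 | step 5 | C6-silyloxy tricyclic isoxazoline (C6–O trans to C26) | COC(OC)[C@@H]1CC[C@@]23[C@@H](O[Si](C)(C)C(C)(C)C)CCC[C@]2(C)ON=C13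
F5 | step 5 | C6-hydroxy tricyclic isoxazoline | COC(OC)[C@@H]1CC[C@@]23[C@@H](O)CCC[C@]2(C)ON=C13
F6 | step 17 | C3 alcohol of ketone 25 | C=C(I)[C@@H]1CC[C@]2([C@H](CCCO)C(=O)CC[C@]2(C)O3)[C@@H]1O[Si]3(C(C)(C)C)C(C)(C)C
F7 | step 17 | C3 2-(diethoxyphosphoryl)propanoate of F6 | C=C(I)[C@@H]1CC[C@]2([C@H](CCCOC(=O)C(C)P(=O)(OCC)OCC)C(=O)CC[C@]2(C)O3)[C@@H]1O[Si]3(C(C)(C)C)C(C)(C)C
F8 | step 17 | eight-membered (Z)-lactone (C1–O–C3; C7=C2) | C=C(I)[C@@H]1CC[C@]2([C@@H]4CCCOC(=O)/C(C)=C4/CC[C@]2(C)O3)[C@@H]1O[Si]3(C(C)(C)C)C(C)(C)C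
F9 | step 17 | (2Z)-C1,C3-diol, silylene intact | C=C(I)[C@@H]1CC[C@]2([C@H](CCCO)/C(=C(/C)CO)CC[C@]2(C)O3)[C@@H]1O[Si]3(C(C)(C)C)C(C)(C)C
F10 | step 17 | (2Z)-enal with free C3 alcohol, silylene intact | C=C(I)[C@@H]1CC[C@]2([C@H](CCCO)/C(=C(/C)C=O)CC[C@]2(C)O3)[C@@H]1O[Si]3(C(C)(C)C)C(C)(C)C
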